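## Retrosynthetic overview
1. The target, an achiral bibenzyl, comes from one hydrogenation of a tetra-O-benzyl (E)-stilbene: C=C becomes CH2–CH2 and four OBn become OH.
2. The stilbene comes from a new four-component Pd/norbornene relay on ring B. Both ortho C–CH2Ar bonds and the ipso C–vinyl bond form in one flask from 1-(benzyloxy)-3-iodobenzene, two 4-(benzyloxy)benzyl chlorides and 3-(benzyloxy)-5-methoxystyrene.
3. The styrene comes from Wittig methylenation of O-benzylated 3-hydroxy-5-methoxybenzaldehyde, and the aryl iodide from O-benzylation of 3-iodophenol.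
4. No ring is built, since all four benzene rings are bought. They are attached to ring B in this order: benzyl para to O, benzyl ortho to O, then the styryl carbon between them.

Assumption 1: the SMILES has no stereocentre and no stereogenic double bond, so the target is achiral and "single enantiomer" needs no action. The stereo-elements that appear on the way (one E-alkene, racemic norbornyl units on palladium) are gone before the last product.

Assumption 2: of the palladium species in the new step, only the three resting points are numbered, with phosphine ligands omitted. The Pd(IV) and Pd–H links between them are not counted as compounds.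

## Route

Step 1
Reactants: 1 3-iodophenol
Product: 2 1-(benzyloxy)-3-iodobenzene
Conditions: BnBr (1.1 equiv), K2CO3 (1.5 equiv), DMF, rt, 6 h
Reagents that add atoms: benzyl bromide, BrCc1ccccc1
Why: Williamson ether synthesis, in which the phenoxide of 1 displaces bromide (SN2) while the aryl iodide is inert to K2CO3; no stereocentre is involved.

Step 2
Reactants: 3 3-hydroxy-5-methoxybenzaldehyde
Product: 4 3-(benzyloxy)-5-methoxybenzaldehyde
Conditions: BnBr (1.1 equiv), K2CO3 (1.5 equiv), DMF, rt, 6 h
Reagents that add atoms: benzyl bromide, BrCc1ccccc1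
Why: Williamson ether synthesis on the only acidic OH; the non-enolisable aldehyde and the methyl ether do not react.

Step 3
Reactants: 4 3-(benzyloxy)-5-methoxybenzaldehyde
Product: 5 1-(benzyloxy)-3-ethenyl-5-methoxybenzene
Conditions: Ph3PCH3Br (1.3 equiv), KOtBu (1.25 equiv), THF, 0 °C to rt
Reagents that add atoms: methyltriphenylphosphonium bromide, [Br-].C[P+](c1ccccc1)(c1ccccc1)c1ccccc1
Why: Wittig methylenation of a non-enolisable aromatic aldehyde with the unstabilised ylide made in the flask; the ethers are inert and a terminal alkene has no geometry to control.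

Step 4
Reactants: 2 1-(benzyloxy)-3-iodobenzene; 5 1-(benzyloxy)-3-ethenyl-5-methoxybenzene; 6 4-(benzyloxy)benzyl chloride (two molecules are built in)
Product: 10 (E)-1-(benzyloxy)-2,4-bis[4-(benzyloxy)benzyl]-3-{2-[3-(benzyloxy)-5-methoxyphenyl]ethenyl}benzene, via first exo,cis aryl-norbornyl palladacycle 7 (not isolated), via mono-benzylated exo,cis aryl-norbornyl palladacycle 8 (not isolated), via {3-(benzyloxy)-2,6-bis[4-(benzyloxy)benzyl]phenyl}palladium(II) chloride 9 (not isolated)
Conditions: Pd(OAc)2 (10 mol %), P(2-furyl)3 (22 mol %), norbornene (5 equiv), Cs2CO3 (5 equiv), 6 (3 equiv), 5 (2 equiv), 4 Å MS, MeCN (0.1 M), 80 °C, sealed tube, 24 h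
Reagents that add atoms: none
Why: Proposed new method: a four-component Pd/norbornene relay in which one aryl iodide takes up two benzylic electrophiles and one styrene; Pd(0)/P(2-furyl)3 inserts into the C–I bond of 2 faster than into the C–Cl bond of 6; exo-syn carbopalladation of norbornene and carbonate-assisted C–H palladation at the open position para to OBn give 7; this electron-rich Pd(II) attacks the very SN2-active 4-alkoxybenzyl chloride to reach Pd(IV), and aryl–CH2 reductive elimination follows; the remaining ortho C–H is flanked only by an ether oxygen whose CH2Ph can turn away, and it is the most acidic C–H of the ring, so it is palladated to 8; a second benzyl transfer fills that position, and only then does the strain of two ortho substituents force β-carbon elimination of norbornene to 9; 9 can no longer hold norbornene and closes the cycle by a Mizoroki–Heck reaction with 5, which gives the E-alkene through syn insertion and syn β-H elimination; the large excess of norbornene returns any mono-benzyl aryl-Pd released too early to the cycle before the slower styrene insertion, and 2 equiv of 5 at a moderate temperature favour Heck capture of 9 over ring closure to a fluorene; the closest known reaction type is the Catellani ortho,ortho'-dialkylation/Heck reaction of aryl iodides with simple primary alkyl halides, in which meta-substituted aryl iodides normally stop after one ortho-functionalisation; new here are the double benzylic transfer, the second palladation next to an alkoxy group and the styrene closure on so crowded an aryl-Pd; no stereocentre is formed.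

Step 5
Reactants: 10 (E)-1-(benzyloxy)-2,4-bis[4-(benzyloxy)benzyl]-3-{2-[3-(benzyloxy)-5-methoxyphenyl]ethenyl}benzene
Product: 11 2,4-bis(4-hydroxybenzyl)-3-[2-(3-hydroxy-5-methoxyphenyl)ethyl]phenol (target)
Conditions: H2 (4 atm), 10 % Pd/C, EtOAc/MeOH 1:1, rt, 24 h
Reagents that add atoms: none
Why: Heterogeneous catalytic hydrogenation saturates the 1,2-disubstituted alkene and hydrogenolyses the four ArO–CH2Ph bonds, while the diarylmethane C–C bonds, the aryl methyl ether and the phenols are inert; no stereocentre is created.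

## Compound list
1 | 3-iodophenol | Oc1cccc(I)c1 | starting material
2 | 1-(benzyloxy)-3-iodobenzene | Ic1cccc(OCc2ccccc2)c1 | intermediate
3 | 3-hydroxy-5-methoxybenzaldehyde | COc1cc(O)cc(C=O)c1 | starting material
4 | 3-(benzyloxy)-5-methoxybenzaldehyde | COc1cc(OCc2ccccc2)cc(C=O)c1 | intermediate
5 | 1-(benzyloxy)-3-ethenyl-5-methoxybenzene | COc1cc(OCc2ccccc2)cc(C=C)c1 | intermediate
6 | 4-(benzyloxy)benzyl chloride, that is 1-(benzyloxy)-4-(chloromethyl)benzene | ClCc1ccc(OCc2ccccc2)cc1 | starting material
7 | first palladacycle: five-membered ring Pd–C3(norbornane, exo)–C2(norbornane, exo)–C(aryl ipso)–C(aryl ortho), with OBn para to the Pd-bound aryl carbon; racemic, one enantiomer drawn, phosphines omitted | [Pd]1c2ccc(OCc5ccccc5)cc2[C@@H]3[C@H]1[C@H]4CC[C@@H]3C4 | intermediate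
8 | second palladacycle: same exo,cis norbornyl unit, with OBn on the carbon next to the Pd-bound aryl carbon and 4-(benzyloxy)benzyl on the other carbon next to the norbornyl-bearing carbon; racemic, one enantiomer drawn, phosphines omitted | [Pd]1c2c(OCc5ccccc5)ccc(Cc5ccc(OCc6ccccc6)cc5)c2[C@@H]3[C@H]1[C@H]4CC[C@@H]3C4 | intermediate
9 | {3-(benzyloxy)-2,6-bis[4-(benzyloxy)benzyl]phenyl}palladium(II) chloride, phosphines omitted | Cl[Pd]c1c(Cc2ccc(OCc3ccccc3)cc2)ccc(OCc2ccccc2)c1Cc1ccc(OCc2ccccc2)cc1 | intermediate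
10 | (E)-1-(benzyloxy)-2,4-bis[4-(benzyloxy)benzyl]-3-{2-[3-(benzyloxy)-5-methoxyphenyl]ethenyl}benzene | COc1cc(OCc2ccccc2)cc(/C=C/c2c(Cc3ccc(OCc4ccccc4)cc3)ccc(OCc3ccccc3)c2Cc2ccc(OCc3ccccc3)cc2)c1 | intermediate
11 | 2,4-bis(4-hydroxybenzyl)-3-[2-(3-hydroxy-5-methoxyphenyl)ethyl]phenol, achiral | COc1cc(O)cc(CCc2c(Cc3ccc(O)cc3)ccc(O)c2Cc2ccc(O)cc2)c1 | target

## Count and risks
Total steps: 5. Longest linear sequence: 4 (3 → 4 → 5 → 10 → 11).

**Most likely to fail, first: step 4 (the new step).** Three things can go wrong: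
- The second C–H palladation next to OBn may be too slow, so a mono-benzylated stilbene leaks out.
- Compound 6 may add to Pd(0).
- The crowded aryl-Pd may close onto a benzyl ring.

The fallback uses known chemistry only. Ring B is built by a Stork–Danheiser sequence and then aromatised. It sets out from 5 and 6 and comes back at 11.

Bought cyclohexane-1,3-dione, bought 4-(benzyloxy)benzaldehyde, Hantzsch ester and L-proline (20 mol %) in CH2Cl2 at rt condense to 2-[4-(benzyloxy)benzylidene]cyclohexane-1,3-dione F1. This is reduced in the same flask to 2-[4-(benzyloxy)benzyl]cyclohexane-1,3-dione F2. i-BuOH and cat. TsOH in toluene (Dean–Stark) give 2-[4-(benzyloxy)benzyl]-3-isobutoxycyclohex-2-en-1-one F3. LDA in THF at −78 °C forms lithium 6-[4-(benzyloxy)benzyl]-5-isobutoxycyclohexa-1,5-dien-1-olate F4. Compound 6 alkylates F4 at the α' carbon to racemic 2,6-bis[4-(benzyloxy)benzyl]-3-isobutoxycyclohex-2-en-1-one F5.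

In parallel, 5 and 9-BBN (THF, rt) give 9-{2-[3-(benzyloxy)-5-methoxyphenyl]ethyl}-9-borabicyclo[3.3.1]nonane F6. H2O2/NaOH gives 2-[3-(benzyloxy)-5-methoxyphenyl]ethan-1-ol F7, and CBr4/PPh3 gives 1-(benzyloxy)-3-(2-bromoethyl)-5-methoxybenzene F8. Mg in THF then gives {2-[3-(benzyloxy)-5-methoxyphenyl]ethyl}magnesium bromide F9.

F9 adds 1,2 to the carbonyl group of F5 to give 2,6-bis[4-(benzyloxy)benzyl]-1-{2-[3-(benzyloxy)-5-methoxyphenyl]ethyl}-3-isobutoxycyclohex-2-en-1-ol F10. 1 M HCl in THF converts F10, with loss of isobutanol and carbonyl transposition, into racemic 2,4-bis[4-(benzyloxy)benzyl]-3-{2-[3-(benzyloxy)-5-methoxyphenyl]ethyl}cyclohex-2-en-1-one F11. F11 already has the O / benzyl / chain / benzyl order of ring B.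

Pd(II)-catalysed aerobic dehydrogenation (Pd(TFA)2 5 mol %, 2-(dimethylamino)pyridine, TsOH, O2 1 atm, DMSO, 80 °C) gives 2,4-bis[4-(benzyloxy)benzyl]-3-{2-[3-(benzyloxy)-5-methoxyphenyl]ethyl}phenol F12. The conditions of step 5 remove its three benzyl groups to give 11.

**Second: step 5.** The alkene sits next to a 2,6-disubstituted ring, and traces of iodide or phosphine from step 4 can poison Pd/C, so saturation may stop short. The fallback separates the two jobs and uses no heterogeneous catalyst. It sets out from 10 and comes back at 11. H2 (1 atm) with [Ir(cod)(PCy3)(py)]PF6 (5 mol %) in CH2Cl2 at rt reduces only the hindered C=C, giving 1-(benzyloxy)-2,4-bis[4-(benzyloxy)benzyl]-3-{2-[3-(benzyloxy)-5-methoxyphenyl]ethyl}benzene F13. BCl3 (8 equiv) and pentamethylbenzene (12 equiv) in CH2Cl2 at −78 °C then take off the four benzyl groups by Lewis-acid cleavage with cation capture. The aryl methyl ether stays, and the product is 11.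

**Third: step 3.** The styrene can be lost through polymerisation during the separation from the phosphorus by-product. The fallback replaces the ylide with an addition/elimination sequence (Peterson). It sets out from 4 and comes back at 5. Me3SiCH2MgCl in THF at 0 °C adds to 4 to give racemic 1-[3-(benzyloxy)-5-methoxyphenyl]-2-(trimethylsilyl)ethan-1-ol F14. Cat. H2SO4 in THF at rt eliminates the silanol to give 5, with only volatile by-products.

## Further compounds
F1 | step 4 | 2-[4-(benzyloxy)benzylidene]cyclohexane-1,3-dione | O=C1CCCC(=O)C1=Cc1ccc(OCc2ccccc2)cc1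
F2 | step 4 | 2-[4-(benzyloxy)benzyl]cyclohexane-1,3-dione | O=C1CCCC(=O)C1Cc1ccc(OCc2ccccc2)cc1
F3 | step 4 | 2-[4-(benzyloxy)benzyl]-3-isobutoxycyclohex-2-en-1-one | CC(C)COC1=C(Cc2ccc(OCc3ccccc3)cc2)C(=O)CCC1
F4 | step 4 | lithium 6-[4-(benzyloxy)benzyl]-5-isobutoxycyclohexa-1,5-dien-1-olate | [Li+].CC(C)COC1=C(Cc2ccc(OCc3ccccc3)cc2)C([O-])=CCC1
F5 | step 4 | 2,6-bis[4-(benzyloxy)benzyl]-3-isobutoxycyclohex-2-en-1-one (racemic) | CC(C)COC1=C(Cc2ccc(OCc3ccccc3)cc2)C(=O)C(Cc2ccc(OCc3ccccc3)cc2)CC1
F6 | step 4 | 9-{2-[3-(benzyloxy)-5-methoxyphenyl]ethyl}-9-borabicyclo[3.3.1]nonane | COc1cc(CCB2C3CCCC2CCC3)cc(OCc2ccccc2)c1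
F7 | step 4 | 2-[3-(benzyloxy)-5-methoxyphenyl]ethan-1-ol | COc1cc(CCO)cc(OCc2ccccc2)c1
F8 | step 4 | 1-(benzyloxy)-3-(2-bromoethyl)-5-methoxybenzene | COc1cc(CCBr)cc(OCc2ccccc2)c1
F9 | step 4 | {2-[3-(benzyloxy)-5-methoxyphenyl]ethyl}magnesium bromide | COc1cc(CC[Mg]Br)cc(OCc2ccccc2)c1
F10 | step 4 | 2,6-bis[4-(benzyloxy)benzyl]-1-{2-[3-(benzyloxy)-5-methoxyphenyl]ethyl}-3-isobutoxycyclohex-2-en-1-ol (racemic mixture of diastereomers) | COc1cc(CCC2(O)C(Cc3ccc(OCc4ccccc4)cc3)CCC(OCC(C)C)=C2Cc2ccc(OCc3ccccc3)cc2)cc(OCc2ccccc2)c1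
F11 | step 4 | 2,4-bis[4-(benzyloxy)benzyl]-3-{2-[3-(benzyloxy)-5-methoxyphenyl]ethyl}cyclohex-2-en-1-one (racemic) | COc1cc(CCC2=C(Cc3ccc(OCc4ccccc4)cc3)C(=O)CCC2Cc2ccc(OCc3ccccc3)cc2)cc(OCc2ccccc2)c1
F12 | step 4 | 2,4-bis[4-(benzyloxy)benzyl]-3-{2-[3-(benzyloxy)-5-methoxyphenyl]ethyl}phenol | COc1cc(CCc2c(Cc3ccc(OCc4ccccc4)cc3)ccc(O)c2Cc2ccc(OCc3ccccc3)cc2)cc(OCc2ccccc2)c1
F13 | step 5 | 1-(benzyloxy)-2,4-bis[4-(benzyloxy)benzyl]-3-{2-[3-(benzyloxy)-5-methoxyphenyl]ethyl}benzene | COc1cc(OCc2ccccc2)cc(CCc2c(Cc3ccc(OCc4ccccc4)cc3)ccc(OCc3ccccc3)c2Cc2ccc(OCc3ccccc3)cc2)c1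
F14 | step 3 | 1-[3-(benzyloxy)-5-methoxyphenyl]-2-(trimethylsilyl)ethan-1-ol (racemic) | COc1cc(OCc2ccccc2)cc(C(O)C[Si](C)(C)C)c1
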